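## Retrosynthetic overview
1. Target 18 comes from its 4'-O-TBS ether 17 by fluoride cleavage in the same flask.
2. Ring A of 17 is cut at C4a–C5 and C7–C8. This [3+3] disconnection gives prenylmalonyl dichloride 12 (C5–C6–C7) and the 6-alkyl-dihydropyranone 14 (C4a, C8a, C8).
3. Ring C of 14 is cut at C2–C3 and O1–C8a (formal hetero-Diels–Alder) into aldehyde 4 and bis(silyloxy)diene 8. Forming C2–C3 sets the only stereocentre.
4. Forward order: ring B is bought, then ring C and ring A form one after the other in one flask from 4 + 8 + 12.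
5. Compounds 4, 8 and 12 each take two steps from prenyl bromide 2 plus 4-hydroxybenzaldehyde 1, acetylacetone 5 or diethyl malonate 9.

Flavanone numbering (O1, C2, C3, C4, C4a, C5–C8, C8a) is used for all intermediates.

Assumption: Ti(OiPr)4/(S)-BINOL is taken to deliver the diene to the Si face of ArCHO, as it does with allyl and dienolate nucleophiles. If the first run shows the opposite sense, (R)-BINOL is used.

## Route

Step 1
Reactants: 1 4-hydroxybenzaldehyde; 2 prenyl bromide
Product: 3 4-hydroxy-3-(3-methylbut-2-enyl)benzaldehyde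
Conditions: KOH, H2O, rt, 24 h; then dilute HCl
Reagents that add atoms: none
Why: In water the phenoxide oxygen is masked by hydrogen bonding, so prenyl bromide alkylates the ortho carbon (phenoxide C-alkylation, para position blocked by CHO), a known if moderate-yielding preparation.

Step 2
Reactants: 3 4-hydroxy-3-(3-methylbut-2-enyl)benzaldehyde
Product: 4 4-(tert-butyldimethylsilyloxy)-3-(3-methylbut-2-enyl)benzaldehyde
Conditions: TBSCl, imidazole, DMF, rt
Reagents that add atoms: tert-butyldimethylsilyl chloride CC(C)(C)[Si](C)(C)Cl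
Why: Standard imidazole-promoted O-silylation gives an aryl TBS ether that survives Lewis acid, catalytic TFA and acyl chlorides and leaves with fluoride.

Step 3
Reactants: 5 acetylacetone; 2 prenyl bromide
Product: 6 8-methylnon-7-ene-2,4-dione
Conditions: LiN(iPr)2 (2.1 equiv), THF, 0 °C; 2, 0 °C to rt; then 1 M HCl
Reagents that add atoms: none
Why: In this Hauser–Harris dianion alkylation the terminal carbanion of the 1,3-dianion is by far the more nucleophilic site, so one prenyl group enters at the methyl carbon only.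

Step 4
Reactants: 6 8-methylnon-7-ene-2,4-dione
Product: 8 (Z)-8-methyl-2,4-bis(trimethylsilyloxy)nona-1,3,7-triene, via monosilyl enol ether 7 (not isolated)
Conditions: Me3SiCl, Et3N, pentane, rt; filter, evaporate; LiN(iPr)2, THF, −78 °C; Me3SiCl, −78 °C to rt
Reagents that add atoms: chlorotrimethylsilane C[Si](C)(C)Cl
Why: Soft silylation of the enol, then kinetic deprotonation at the unhindered CH3 and O-silylation, gives the Chan-type 1,3-bis(silyloxy)diene with a free CH2= terminus (two-stage enol silylation).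

Step 5
Reactants: 9 diethyl malonate; 2 prenyl bromide
Product: 11 2-(3-methylbut-2-enyl)malonic acid, via diethyl prenylmalonate 10 (not isolated)
Conditions: NaOEt, EtOH, 0 °C to rt; KOH, H2O–EtOH, 60 °C; then 2 M HCl, 0 °C
Reagents that add atoms: potassium hydroxide [K+].[OH-]
Why: This is a malonic ester synthesis stopped before decarboxylation, in which SN2 alkylation of sodiomalonate, saponification and cold acidification all leave the trisubstituted alkene untouched.

Step 6
Reactants: 11 2-(3-methylbut-2-enyl)malonic acid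
Product: 12 2-(3-methylbut-2-enyl)malonyl dichloride
Conditions: (COCl)2 (2.5 equiv), DMF (cat.), CH2Cl2, 0 °C to rt; evaporate, use at once
Reagents that add atoms: oxalyl chloride O=C(Cl)C(=O)Cl
Why: Vilsmeier-type activation converts both acids into acid chlorides with only gaseous by-products, as is routine for acids that carry prenyl groups.

Step 7
Reactants: 4 4-(tert-butyldimethylsilyloxy)-3-(3-methylbut-2-enyl)benzaldehyde; 8 (Z)-8-methyl-2,4-bis(trimethylsilyloxy)nona-1,3,7-triene; 12 2-(3-methylbut-2-enyl)malonyl dichloride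
Product: 18 (2S)-5,7-dihydroxy-2-[4-hydroxy-3-(3-methylbut-2-enyl)phenyl]-6,8-bis(3-methylbut-2-enyl)chroman-4-one, via silyl aldol adduct 13 (not isolated), via dihydropyranone 14 (not isolated), via chlorocarbonyl ketene 15 (not isolated), via acylpyranone 16 (not isolated), via silyl flavanone 17 (not isolated)
Conditions: 4 (1.1 equiv), 8 (1.0 equiv), Ti(OiPr)4 (10 mol %), (S)-BINOL (10 mol %), 4 Å MS, Et2O, −20 °C; TFA (30 mol %), 0 °C; 2,6-di-tert-butyl-4-methylpyridine (3 equiv), 12 (1.3 equiv, slow addition), −20 to 35 °C; KHF2, MeOH, rt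
Reagents that add atoms: none
Why: Proposed new method: the Ti(OiPr)4/BINOL vinylogous Mukaiyama aldol adds the CH2= terminus of 8 to the Si face of 4 and so sets C2 as S in 13, catalytic acid then closes O1 onto the silyloxy-enone carbon with loss of (Me3Si)2O and without touching the C2–O bond (the formal hetero-Diels–Alder route to dihydropyranones, ring C), the enol-ether carbon C4a of 14 is acylated by ketene 15 released from 12 to give 16, the doubly vinylogous C8–H of 16 tautomerises to a dienol that closes on the remaining acyl chloride or its acylketene (6π closure of a dienylketene) and aromatises to ring A, the hindered pyridine holds the HCl away from the prenyl groups and the stereocentre, KHF2 finally frees the 4'-phenol under non-basic conditions that do not open ring C, and the closest known reaction type is the Effenberger cyclisation of enol ethers by malonyl dichloride to phloroglucinol monoethers, which tolerates prenyl groups.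

## Compound list
1 | 4-hydroxybenzaldehyde | O=Cc1ccc(O)cc1 | starting material
2 | prenyl bromide (1-bromo-3-methylbut-2-ene) | CC(C)=CCBr | starting material
3 | 4-hydroxy-3-(3-methylbut-2-enyl)benzaldehyde | CC(C)=CCc1cc(C=O)ccc1O | intermediate
4 | 4-(tert-butyldimethylsilyloxy)-3-(3-methylbut-2-enyl)benzaldehyde | CC(C)=CCc1cc(C=O)ccc1O[Si](C)(C)C(C)(C)C | intermediate
5 | acetylacetone (pentane-2,4-dione) | CC(=O)CC(C)=O | starting material
6 | 8-methylnon-7-ene-2,4-dione | CC(=O)CC(=O)CCC=C(C)C | intermediate
7 | (Z)-8-methyl-4-(trimethylsilyloxy)nona-3,7-dien-2-one (equilibrates with its 2-silyloxy isomer by O-to-O silyl shift) | CC(=O)/C=C(\O[Si](C)(C)C)CCC=C(C)C | intermediate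
8 | (Z)-8-methyl-2,4-bis(trimethylsilyloxy)nona-1,3,7-triene | C=C(O[Si](C)(C)C)/C=C(\O[Si](C)(C)C)CCC=C(C)C | intermediate
9 | diethyl malonate | CCOC(=O)CC(=O)OCC | starting material
10 | diethyl 2-(3-methylbut-2-enyl)malonate | CCOC(=O)C(CC=C(C)C)C(=O)OCC | intermediate
11 | 2-(3-methylbut-2-enyl)malonic acid | CC(C)=CCC(C(=O)O)C(=O)O | intermediate
12 | 2-(3-methylbut-2-enyl)malonyl dichloride | CC(C)=CCC(C(=O)Cl)C(=O)Cl | intermediate
13 | (1S,4Z)-1-[4-(tert-butyldimethylsilyloxy)-3-(3-methylbut-2-enyl)phenyl]-9-methyl-1,5-bis(trimethylsilyloxy)deca-4,8-dien-3-one | CC(C)=CCc1cc([C@@H](O[Si](C)(C)C)CC(=O)/C=C(\O[Si](C)(C)C)CCC=C(C)C)ccc1O[Si](C)(C)C(C)(C)C | intermediate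
14 | (2S)-2-[4-(tert-butyldimethylsilyloxy)-3-(3-methylbut-2-enyl)phenyl]-6-(4-methylpent-3-enyl)-2,3-dihydro-4H-pyran-4-one | CC(C)=CCc1cc([C@@H]2CC(=O)C=C(CCC=C(C)C)O2)ccc1O[Si](C)(C)C(C)(C)C | intermediate
15 | (chlorocarbonyl)(3-methylbut-2-enyl)ketene | CC(C)=CCC(=C=O)C(=O)Cl | intermediate
16 | 2-{[(2S)-2-aryl-6-(4-methylpent-3-enyl)-4-oxo-2,3-dihydro-4H-pyran-5-yl]carbonyl}-5-methylhex-4-enoyl chloride, aryl as in 14, epimers at the enolisable malonyl CH | CC(C)=CCc1cc([C@@H]2CC(=O)C(C(=O)C(CC=C(C)C)C(=O)Cl)=C(CCC=C(C)C)O2)ccc1O[Si](C)(C)C(C)(C)C | intermediate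
17 | (2S)-2-[4-(tert-butyldimethylsilyloxy)-3-(3-methylbut-2-enyl)phenyl]-5,7-dihydroxy-6,8-bis(3-methylbut-2-enyl)chroman-4-one | CC(C)=CCc1cc([C@@H]2CC(=O)c3c(O)c(CC=C(C)C)c(O)c(CC=C(C)C)c3O2)ccc1O[Si](C)(C)C(C)(C)C | intermediate
18 | (2S)-5,7-dihydroxy-2-[4-hydroxy-3-(3-methylbut-2-enyl)phenyl]-6,8-bis(3-methylbut-2-enyl)chroman-4-one, i.e. (2S)-6,8,3'-triprenylnaringenin | CC(C)=CCc1cc([C@@H]2CC(=O)c3c(O)c(CC=C(C)C)c(O)c(CC=C(C)C)c3O2)ccc1O | target

## Step count
- Total step count: 7.
- Longest linear sequence: 3 (for example 1 to 3 to 4 to 18; the branches through 8 and through 12 are equally long).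

## Steps most likely to fail

**First, step 7.**
- The weak point is the intermolecular C-acylation of the vinylogous ester 14. It may go to the C4 carbonyl oxygen or not proceed at all.
- The fallback makes the C4a–C5 bond before either ring exists. It sets out from 13, taken from the aldol stage by filtration and evaporation, and from 10, now isolated.
- One equivalent of KOH in EtOH turns 10 into ethyl hydrogen 2-(3-methylbut-2-enyl)malonate F1. Then (COCl)2 and catalytic DMF give ethyl 2-(chlorocarbonyl)-5-methylhex-4-enoate F2.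
- ZnCl2-catalysed C-acylation of the silyl enol ether of 13 by F2 in CH2Cl2 gives the (S)-triacylmethane F3.
- Catalytic TFA closes ring C to the acylpyranone ester F4. Whichever of the two ketones on C4a condenses with O1, the same ring A results.
- Heating the same solution in xylene at 140 °C closes ring A by loss of EtOH (acylketene formation, then 6π closure).
- The fallback comes back to the route at 17, which is desilylated with KHF2 as before.

**Second, step 4.**
- Kinetic deprotonation of the unsymmetrical monosilyl ether 7 may also occur at the CH2 next to the chain, which gives the internal diene.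
- The fallback removes the regiochemical question by changing the order of events. It sets out from 5.
- Compound 5 is silylated in the same two stages to (Z)-2,4-bis(trimethylsilyloxy)penta-1,3-diene F5, which has only one kind of terminus.
- The Ti(OiPr)4/(S)-BINOL aldol of F5 with 4, followed by a citric acid work-up, gives (S)-1-[4-(tert-butyldimethylsilyloxy)-3-(3-methylbut-2-enyl)phenyl]-1-hydroxyhexane-3,5-dione F6.
- LiN(iPr)2 (3.1 equiv) forms the alkoxide dianion. Bromide 2 alkylates it at the terminal CH3 to give (S)-1-aryl-1-hydroxy-9-methyldec-8-ene-3,5-dione F7.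
- Catalytic TFA over acid-washed sieves dehydrates F7. The fallback comes back to the route at 14, to which the pyridine base and 12 are added as in step 7.

**Third, step 1.**
- O-alkylation and double alkylation keep the yield of direct C-prenylation low.
- The fallback replaces intermolecular C-alkylation by a sigmatropic transfer. It sets out from 1.
- Compound 1 is O-alkylated with tert-butyl 2-methylbut-3-en-2-yl carbonate and Pd(PPh3)4 in THF to give 4-(2-methylbut-3-en-2-yloxy)benzaldehyde F8.
- Aromatic Claisen rearrangement of F8 in N,N-diethylaniline at 150 °C delivers the linear prenyl group to the ortho carbon. The fallback comes back to the route at 3.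

## Further compounds
F1 | step 7 | ethyl hydrogen 2-(3-methylbut-2-enyl)malonate | CCOC(=O)C(CC=C(C)C)C(=O)O
F2 | step 7 | ethyl 2-(chlorocarbonyl)-5-methylhex-4-enoate | CCOC(=O)C(CC=C(C)C)C(=O)Cl
F3 | step 7 | (S)-triacylmethane: ethyl 2-(3-methylbut-2-enyl)-3-oxo-4-(5-methylhex-4-enoyl)-5-oxo-7-aryl-7-(trimethylsilyloxy)heptanoate, aryl as in 14 | CC(C)=CCc1cc([C@@H](O[Si](C)(C)C)CC(=O)C(C(=O)CCC=C(C)C)C(=O)C(CC=C(C)C)C(=O)OCC)ccc1O[Si](C)(C)C(C)(C)C
F4 | step 7 | ethyl 2-{[(2S)-2-aryl-6-(4-methylpent-3-enyl)-4-oxo-2,3-dihydro-4H-pyran-5-yl]carbonyl}-5-methylhex-4-enoate, aryl as in 14 | CC(C)=CCc1cc([C@@H]2CC(=O)C(C(=O)C(CC=C(C)C)C(=O)OCC)=C(CCC=C(C)C)O2)ccc1O[Si](C)(C)C(C)(C)C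
F5 | step 4 | (Z)-2,4-bis(trimethylsilyloxy)penta-1,3-diene | C=C(O[Si](C)(C)C)/C=C(\O[Si](C)(C)C)C
F6 | step 4 | (S)-1-[4-(tert-butyldimethylsilyloxy)-3-(3-methylbut-2-enyl)phenyl]-1-hydroxyhexane-3,5-dione | CC(C)=CCc1cc([C@@H](O)CC(=O)CC(C)=O)ccc1O[Si](C)(C)C(C)(C)C
F7 | step 4 | (S)-1-[4-(tert-butyldimethylsilyloxy)-3-(3-methylbut-2-enyl)phenyl]-1-hydroxy-9-methyldec-8-ene-3,5-dione | CC(C)=CCc1cc([C@@H](O)CC(=O)CC(=O)CCC=C(C)C)ccc1O[Si](C)(C)C(C)(C)C
F8 | step 1 | 4-(2-methylbut-3-en-2-yloxy)benzaldehyde | C=CC(C)(C)Oc1ccc(C=O)cc1
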